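**Plan**
- Core ring numbering (each half): C1–O, C2 = biaryl carbon, C3 = side-chain carbon, C4–O, C5–O, C6–CH3. The molecule is C2-symmetric, and each C3 carries an ethylene bridge Cα–Cβ to the same 2-methoxyphenyl ring, so one 3,3′-dialdehyde and one benzylic ylide serve both ends.
- Retrosynthesis: C5–OH goes back to C5–OMe and the quinone C1=O/C4=O back to aryl methyl ethers. Both Cα–Cβ bonds are then cut as Cα=Cβ (two-fold Wittig), followed by the two C3–CHO bonds, the C2–C2′ biaryl bond and the C6–CH3 bond.
- Forward: no ring is built. 1,2,4-Trimethoxybenzene is methylated, brominated and homocoupled, and the biaryl is formylated at C3/C3′. Both side chains are then attached in one operation, followed by hydrogenation, oxidation to the bis(quinone) and ether hydrolysis.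
- Stereochemistry: the target has no stereocentre. The alkene geometry from the olefination is erased by hydrogenation.

Key step: step 6

Remark: the target SMILES carries no stereodescriptor, so the hindered biaryl axis is taken as racemic and is not controlled.

**Step 1**
Reactants: 1 (1,2,4-trimethoxybenzene); 2 (iodomethane)
Product: 4 trimethoxytoluene (1,2,4-trimethoxy-3-methylbenzene), via aryllithium 3 (not isolated)
Conditions: n-BuLi, THF, 0 °C to rt; then MeI, −78 °C to rt
Reagents that add atoms: none
Why: Directed ortho-metalation removes the C3–H of 1, the only ring proton flanked by two methoxy groups (those at C2 and C4), and the aryllithium is methylated by iodomethane in an SN2 reaction.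

**Step 2**
Reactants: 4 (1,2,4-trimethoxy-3-methylbenzene)
Product: 5 aryl bromide (1-bromo-2,4,5-trimethoxy-3-methylbenzene)
Conditions: NBS, MeCN, 0 °C to rt
Reagents that add atoms: N-bromosuccinimide, O=C1CCC(=O)N1Br
Why: Electrophilic aromatic bromination should take position 5 of 4, which is ortho to the 4-methoxy and para to the 2-methoxy group and becomes C2 of the core numbering, whereas position 6 has only one ortho methoxy group.

**Step 3**
Reactants: 5 (1-bromo-2,4,5-trimethoxy-3-methylbenzene, two molecules)
Product: 6 biaryl (2,2′,4,4′,5,5′-hexamethoxy-3,3′-dimethyl-1,1′-biphenyl)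
Conditions: NiCl2(PPh3)2 (cat.), PPh3, Zn dust, Et4NI, THF, 50 °C
Reagents that add atoms: none
Why: In this nickel-mediated reductive homocoupling (Ullmann-type), zerovalent nickel made from NiCl2(PPh3)2 and zinc inserts into the C–Br bond and joins two aryl groups at C2/C2′, and unlike the copper version it needs no electron-poor or ortho-activated halide and tolerates the single ortho methoxy group.

**Step 4**
Reactants: 6 (hexamethoxy-dimethylbiphenyl); 7 (dichloromethyl methyl ether)
Product: 9 dialdehyde (3,3′,4,4′,6,6′-hexamethoxy-5,5′-dimethyl-[1,1′-biphenyl]-2,2′-dicarbaldehyde), via bis(chloromethoxymethyl)biaryl 8 (not isolated)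
Conditions: Cl2CHOMe (excess), TiCl4, CH2Cl2, −20 to 0 °C; then ice-cold 1 M HCl
Reagents that add atoms: water, O
Why: In this Rieche formylation the TiCl4-activated chloro(methoxy)carbenium ion can only attack the one unsubstituted carbon of each ring (core C3 and C3′), which is ortho to the C4 methoxy group and para to the C6 methyl group, and the α-chloro ethers are hydrolysed to the aldehydes on aqueous work-up.

**Step 5**
Reactants: 10 (2-methoxybenzyl chloride); 11 (triphenylphosphine)
Product: 12 phosphonium salt ((2-methoxybenzyl)triphenylphosphonium chloride)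
Conditions: PPh3, toluene, reflux
Reagents that add atoms: none
Why: SN2 quaternisation of triphenylphosphine by a benzylic chloride is the standard preparation of benzylic Wittig salts, and the salt should crystallise from toluene.

**Step 6**
Reactants: 9 (biaryl 2,2′-dicarbaldehyde); 12 ((2-methoxybenzyl)triphenylphosphonium chloride, about 2.6 equiv)
Product: 14 bis(stilbene) (2,2′-bis[2-(2-methoxyphenyl)ethenyl]-3,3′,4,4′,6,6′-hexamethoxy-5,5′-dimethyl-1,1′-biphenyl; E/Z mixture drawn as E,E), via phosphonium ylide 13 (not isolated)
Conditions: KOtBu, THF, 0 °C; then 9, 0 °C to rt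
Reagents that add atoms: none
Why: KOtBu converts 12 into the semi-stabilised benzylic ylide 13, which adds to each formyl carbon to give an oxaphosphetane that collapses by cycloreversion to the Cα=Cβ double bond and Ph3PO, so both ethylene bridges are laid down in one operation. The closest known reaction type is the Wittig olefination of aryl aldehydes with benzyltriphenylphosphonium ylides, including two-fold versions on biphenyl-2,2′-dicarbaldehydes. No ring is closed and no stereocentre is created; the alkenes are expected as an E/Z mixture, which is irrelevant because step 7 saturates both. The step needs complete conversion of two formyl groups that each sit between the biaryl bond (C2) and the C4 methoxy group, without base-induced Cannizzaro-type reaction between the neighbouring aldehydes. This is secured by preforming an excess of the ylide so that no free alkoxide meets 9, by the small planar nucleophilic ylide carbon, and by the absence of enolisable or otherwise electrophilic sites in 9, whose other groups are only aryl methyl ethers. Because the two rings are held roughly perpendicular, the two aldehydes should react independently of each other.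

**Step 7**
Reactants: 14 (bis(stilbene), E/Z mixture)
Product: 15 bis(bibenzyl) (3,3′,4,4′,6,6′-hexamethoxy-2,2′-bis[2-(2-methoxyphenyl)ethyl]-5,5′-dimethyl-1,1′-biphenyl)
Conditions: H2 (1 atm), 10% Pd/C, EtOAc, rt
Reagents that add atoms: none
Why: Heterogeneous catalytic hydrogenation of 1,2-diarylalkenes over Pd/C takes every alkene isomer to the same saturated product, and the aryl methyl ethers have no benzylic C–O bond that could be hydrogenolysed.

**Step 8**
Reactants: 15 (hexamethoxy bis(bibenzyl))
Product: 16 bis(methoxyquinone) (5,5′-dimethoxy-3,3′-bis[2-(2-methoxyphenyl)ethyl]-6,6′-dimethyl-2,2′-bi(1,4-benzoquinone))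
Conditions: (NH4)2Ce(NO3)6 (excess), MeCN/H2O, 0 °C
Reagents that add atoms: water, O
Why: Oxidative demethylation of 1,4-dimethoxyarenes by tetravalent cerium should act only on the two hexasubstituted trimethoxy rings, which are far more electron-rich than the pendant monomethoxy rings, and give the para-quinones across C1/C4 with the C5 methoxy group left as a vinylogous ester; an ortho-quinone formed across C4/C5 would be hydrolysed in step 9 to the same hydroxyquinone tautomer.

**Step 9**
Reactants: 16 (bis(methoxyquinone))
Product: 18 target (5,5′-dihydroxy-3,3′-bis[2-(2-methoxyphenyl)ethyl]-6,6′-dimethyl-2,2′-bi(1,4-benzoquinone)), via disodium bis(quinonolate) 17 (not isolated)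
Conditions: 1 M aq NaOH, THF, rt, under Ar; then 1 M HCl
Reagents that add atoms: sodium hydroxide, [Na+].[OH-]
Why: Base hydrolysis of a vinylogous ester by addition–elimination lets hydroxide add at C5 of each fully substituted methoxyquinone and expel methoxide to give the resonance-stabilised hydroxyquinone anion, which is protonated on acidification, while the aryl methyl ethers of the pendant rings are inert.

**Compound list**
1 | 1,2,4-trimethoxybenzene | COc1ccc(OC)c(OC)c1 | starting material
2 | iodomethane | CI | starting material
3 | 2,3,6-trimethoxyphenyllithium | [Li]c1c(OC)ccc(OC)c1OC | intermediate (not isolated)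
4 | 1,2,4-trimethoxy-3-methylbenzene | COc1ccc(OC)c(C)c1OC | intermediate
5 | 1-bromo-2,4,5-trimethoxy-3-methylbenzene | COc1cc(Br)c(OC)c(C)c1OC | intermediate
6 | 2,2′,4,4′,5,5′-hexamethoxy-3,3′-dimethyl-1,1′-biphenyl | COc1cc(-c2cc(OC)c(OC)c(C)c2OC)c(OC)c(C)c1OC | intermediate
7 | dichloromethyl methyl ether | COC(Cl)Cl | starting material
8 | 2,2′-bis[chloro(methoxy)methyl]-3,3′,4,4′,6,6′-hexamethoxy-5,5′-dimethyl-1,1′-biphenyl (mixture of stereoisomers) | COc1c(C)c(OC)c(-c2c(C(Cl)OC)c(OC)c(OC)c(C)c2OC)c(C(Cl)OC)c1OC | intermediate (not isolated)
9 | 3,3′,4,4′,6,6′-hexamethoxy-5,5′-dimethyl-[1,1′-biphenyl]-2,2′-dicarbaldehyde | COc1c(C)c(OC)c(-c2c(C=O)c(OC)c(OC)c(C)c2OC)c(C=O)c1OC | intermediate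
10 | 2-methoxybenzyl chloride | COc1ccccc1CCl | starting material
11 | triphenylphosphine | c1ccc(cc1)P(c1ccccc1)c1ccccc1 | starting material
12 | (2-methoxybenzyl)triphenylphosphonium chloride | COc1ccccc1C[P+](c1ccccc1)(c1ccccc1)c1ccccc1.[Cl-] | intermediate
13 | (2-methoxybenzylidene)triphenylphosphorane | COc1ccccc1C=P(c1ccccc1)(c1ccccc1)c1ccccc1 | intermediate (not isolated)
14 | 2,2′-bis[2-(2-methoxyphenyl)ethenyl]-3,3′,4,4′,6,6′-hexamethoxy-5,5′-dimethyl-1,1′-biphenyl (E/Z mixture, drawn as E,E) | COc1ccccc1/C=C/c1c(OC)c(OC)c(C)c(OC)c1-c1c(/C=C/c2ccccc2OC)c(OC)c(OC)c(C)c1OC | intermediate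
15 | 3,3′,4,4′,6,6′-hexamethoxy-2,2′-bis[2-(2-methoxyphenyl)ethyl]-5,5′-dimethyl-1,1′-biphenyl | COc1ccccc1CCc1c(OC)c(OC)c(C)c(OC)c1-c1c(CCc2ccccc2OC)c(OC)c(OC)c(C)c1OC | intermediate
16 | 5,5′-dimethoxy-3,3′-bis[2-(2-methoxyphenyl)ethyl]-6,6′-dimethyl-2,2′-bi(1,4-benzoquinone) | COc1ccccc1CCC1=C(C2=C(CCc3ccccc3OC)C(=O)C(OC)=C(C)C2=O)C(=O)C(C)=C(OC)C1=O | intermediate
17 | disodium salt of the bis(hydroxyquinone) | COc1ccccc1CCC1=C(C2=C(CCc3ccccc3OC)C(=O)C([O-])=C(C)C2=O)C(=O)C(C)=C([O-])C1=O.[Na+].[Na+] | intermediate (not isolated)
18 | 5,5′-dihydroxy-3,3′-bis[2-(2-methoxyphenyl)ethyl]-6,6′-dimethyl-2,2′-bi(1,4-benzoquinone) | COc1ccccc1CCC1=C(C2=C(CCc3ccccc3OC)C(=O)C(O)=C(C)C2=O)C(=O)C(C)=C(O)C1=O | target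

**Step count**
Total steps: 9. Longest linear sequence: 8 (steps 1–4 and 6–9; step 5 is a one-step side branch).

**Steps most likely to fail**

Step 4 (two-fold Rieche formylation). The second formylation may stall because each C3 lies between the biaryl bond and a methoxy group. TiCl4 may also strip the methyl group from the C4 ether once the neighbouring formyl group chelates the metal. The fallback sets out from bromide 5 and formylates the monomer first (Cl2CHOMe, TiCl4, CH2Cl2, 0 °C, aqueous work-up). The only free position lies between Br and OMe, so this should give 2-bromo-3,5,6-trimethoxy-4-methylbenzaldehyde F1. Its C–Br bond is then activated by the ortho formyl group for a classical copper-mediated Ullmann coupling (Cu powder, DMF, reflux). This forms the C2–C2′ bond and comes back to the route at dialdehyde 9, bypassing steps 3 and 4.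

Step 9 (hydroxide hydrolysis). The bis(quinone) may degrade in base before both substitutions at C5 are complete. The likely pathways are deprotonation of the quinone-bound CH3 and CH2 groups to quinone methides and hydroxide addition at the carbonyl carbons. The fallback sets out from bis(methoxyquinone) 16 and cleaves the O–CH3 bond instead of the C5–O bond. LiI in EtOAc at reflux is the known SN2 dealkylation of methyl esters and their vinylogues, and here the hydroxyquinone anion is a vinylogous carboxylate leaving group. It should give dilithium bis(quinonolate) F2 and iodomethane with no hydroxide present. Dilute HCl in the work-up then comes back to the route at target 18. The unactivated methyl ethers of the pendant rings should not react.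

Step 3 (nickel-mediated homocoupling). The arylnickel intermediate may be protonated, returning arene 4 by hydrodebromination, faster than it engages a second molecule of the electron-rich bromide. The fallback sets out from bromide 5 and differentiates the two halves. Bromine–lithium exchange (n-BuLi, THF, −78 °C), B(OiPr)3 and acidic work-up should give (2,4,5-trimethoxy-3-methylphenyl)boronic acid F3. Suzuki–Miyaura coupling of F3 with a second equivalent of 5 (Pd(PPh3)4, K2CO3, DME/H2O, 85 °C) then comes back to the route at biaryl 6.

**Further compounds**
F1 | step 4 | 2-bromo-3,5,6-trimethoxy-4-methylbenzaldehyde | COc1c(C=O)c(Br)c(OC)c(C)c1OC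
F2 | step 9 | dilithium salt of the bis(hydroxyquinone) | COc1ccccc1CCC1=C(C2=C(CCc3ccccc3OC)C(=O)C([O-])=C(C)C2=O)C(=O)C(C)=C([O-])C1=O.[Li+].[Li+]
F3 | step 3 | (2,4,5-trimethoxy-3-methylphenyl)boronic acid | COc1cc(B(O)O)c(OC)c(C)c1OC
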